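**Remark:** positions follow eudesmane numbering of the target (ring A = C1–C5 and C10, ring B = C5–C10, C11–C13 on C7, C14 = methyl on C10, C15 on C4; β = the face of the C10 methyl group); commercial (+)-dihydrocarvone is used as its mixture of C2 epimers (drawn as the 2R,5R isomer), which converge at the enamine in step 1.

**Retrosynthetic overview**
1. The C15–O ester is made last by Mitsunobu coupling of the ring A allylic alcohol with (Z)-p-coumaric acid; the C12 methyl ester comes from carbonylation of an enol triflate derived from the C7 isopropenyl group.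
2. Key disconnection: the C2–C3 bond of ring A, leading back to a monocyclic ring B acid with a CH2CH2CO2H arm on C10 and a C(=CH2)CO2Me group on C5. In the forward direction one operation extrudes CO2, closes ring A and leaves the C3=C4–C15 enoate.
3. Enabling feature: C3=C4–C15 of ring A is the β-carbon, α-carbon and carbonyl of an α-substituted acrylate hung on C5, and C2 ends a two-carbon arm on the neighbouring quaternary C10 of ring B. A C2 radical therefore reaches the unsubstituted C3 through a chair-like six-membered transition state, and the C4 radical is desaturated toward C3.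
4. The ring B acid comes from (+)-dihydrocarvone: C7 from the chiral pool, C10 by a chiral-imine Michael addition, the C4–C5 bond by enol triflate coupling, C5 by conjugate reduction and equilibration, C3/C15 by triflation and carbonylation.
5. Ring order: ring B (from the terpene) first, ring A second (step 8), side chains last.

Key step: step 8

**Route**

Step 1
Reactants: 1 (+)-dihydrocarvone; 2 (R)-1-phenylethylamine; 3 tert-butyl acrylate
Product: 6 tert-butyl 3-[(1S,4R)-1-methyl-2-oxo-4-(prop-1-en-2-yl)cyclohexyl]propanoate (10β-methyl cis to the 7β-isopropenyl group; propanoate arm α), via imine 4 (not isolated), via alkylated imine 5 (not isolated)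
Conditions: 2 (1.05 equiv), TsOH·H2O (1 mol %), toluene, reflux, Dean–Stark trap; then 3 (3 equiv), THF, 60 °C; then 20% aq. AcOH, 25 °C
Reagents that add atoms: water, O
Why: Chiral-imine Michael addition through the more substituted secondary enamine (aza-ene-like transition state) should alkylate C10 regioselectively, the (R)-phenylethyl group directing the acrylate to the face trans to the isopropenyl group so that the new quaternary centre carries its methyl cis to the C7 substituent.

Step 2
Reactants: 6 keto ester
Product: 7 C5–C6 enol triflate of 6 (cyclohexenyl triflate next to the quaternary C10)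
Conditions: KN(SiMe3)2 (1.1 equiv), THF, −78 °C; then PhNTf2 (1.1 equiv), −78 to 0 °C
Reagents that add atoms: N-phenylbis(trifluoromethanesulfonimide) (PhNTf2), O=S(=O)(N(c1ccccc1)S(=O)(=O)C(F)(F)F)C(F)(F)F
Why: Enol triflate formation; the ketone can enolize only toward C6 because C10 is quaternary, and the ester α-protons are much less acidic.

Step 3
Reactants: 7 enol triflate
Product: 9 methyl enone (acetyl group on C5 of the C5=C6 cyclohexene), via ethoxy diene 8 (not isolated)
Conditions: tributyl(1-ethoxyvinyl)stannane (1.3 equiv), Pd(PPh3)4 (5 mol %), LiCl (3 equiv), CuI (10 mol %), 1,4-dioxane, 90 °C; then 1 M HCl, THF, 25 °C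
Reagents that add atoms: tributyl(1-ethoxyvinyl)stannane, CCCC[Sn](CCCC)(CCCC)C(=C)OCC; water, O
Why: Stille coupling of the hindered vinyl triflate with an acyl-anion equivalent, then mild enol ether hydrolysis, should attach the C4 carbonyl carbon to C5 without touching the tert-butyl ester or the isopropenyl group.

Step 4
Reactants: 9 methyl enone
Product: 11 methyl ketone with 5α-H (acetyl β and equatorial, trans to the C10 propanoate arm, cis to the 7β-isopropenyl group), via C5-epimeric ketone 10 (not isolated)
Conditions: [(Ph3P)CuH]6 (5 mol %), PhMe2SiH (1.5 equiv), t-BuOH (1.5 equiv), toluene, 25 °C; then NaOMe (0.2 equiv), MeOH, 25 °C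
Reagents that add atoms: none
Why: Copper hydride conjugate reduction should deliver hydride to C6 chemoselectively, and base equilibration at the enolizable C5 should favour the equatorial acetyl group (thermodynamic control of the new C5 stereocentre); recovered C5 epimer can be re-equilibrated.

Step 5
Reactants: 11 methyl ketone
Product: 12 terminal enol triflate (C5 carries C(OTf)=CH2; the CH2 is the future C3)
Conditions: KN(SiMe3)2 (1.1 equiv), THF, −78 °C; then PhNTf2 (1.1 equiv)
Reagents that add atoms: N-phenylbis(trifluoromethanesulfonimide) (PhNTf2), O=S(=O)(N(c1ccccc1)S(=O)(=O)C(F)(F)F)C(F)(F)F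
Why: Kinetic enol triflate formation; the bulky amide should deprotonate the methyl group and not the hindered C5 methine, so C5 keeps its configuration.

Step 6
Reactants: 12 terminal enol triflate
Product: 13 acrylate tert-butyl ester (C5 carries C(=CH2)CO2Me: C3 is the CH2, C4 the α-carbon, C15 the ester carbon)
Conditions: Pd(OAc)2 (5 mol %), PPh3 (10 mol %), CO (1 atm), MeOH (20 equiv), Et3N (2 equiv), DMF, 50 °C
Reagents that add atoms: carbon monoxide, [C-]#[O+]; methanol, CO
Why: Palladium-catalysed alkoxycarbonylation of a vinyl triflate (oxidative addition to zerovalent palladium, CO insertion, methanolysis) should give the α-substituted acrylate.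

Step 7
Reactants: 13 acrylate tert-butyl ester
Product: 14 acid (C10 carries methyl and CH2CH2CO2H; C5 carries C(=CH2)CO2Me; C7 carries isopropenyl)
Conditions: ZnBr2 (5 equiv), CH2Cl2, 25 °C
Reagents that add atoms: none
Why: Lewis-acid-mediated tert-butyl ester cleavage (loss of isobutene) should free the acid while leaving the methyl acrylate and the isopropenyl group intact.

Step 8
Reactants: 14 acid
Product: 15 methyl 5α-H-eudesma-3,11-dien-15-oate (trans-fused decalin; C3=C4 conjugated with the C15 methyl ester; 7β-isopropenyl; 10β-methyl)
Conditions: 9-mesityl-10-methylacridinium tetrafluoroborate (5 mol %), Co(dmgH)2(py)Cl (3 mol %), K3PO4 (0.2 equiv), MeCN/toluene 1:1 (5 mM), blue LEDs (450 nm), 25 °C, Ar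
Reagents that add atoms: none
Why: The excited acridinium oxidizes the carboxylate, CO2 is lost and the primary C2 radical adds to C3, the unsubstituted terminus of the acrylate on C5; divalent cobalt then removes a hydrogen atom from C3 of the tertiary C4 α-ester radical, giving the C3=C4 bond, and the hydride leaves with the acid proton as H2. The closest known reaction type is the photoredox/cobaloxime decarboxylative radical Heck-type coupling of aliphatic acids with alkenes, used here intramolecularly. Ring A is closed in the 6-endo-trig mode, preferred over 5-exo because C4 is fully substituted and the nucleophilic alkyl radical is polarity-matched with the acrylate β-carbon C3. No new stereocentre is formed; the trans-diequatorial arms on C10 and C5, fixed in steps 1 and 4, translate into the trans ring fusion. The step needs hydrogen removal from C3 rather than C5, which the two unhindered secondary C3–H bonds (against one methine C5–H next to the quaternary C10) should secure for the bulky cobaloxime, and it needs cyclization before cobalt captures the C2 radical, which high dilution and low cobalt loading favour.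

Step 9
Reactants: 15 bicyclic enoate
Product: 16 methyl ketone (7β-acetyl in place of isopropenyl; ring A enoate unchanged)
Conditions: O3 (1.0 equiv), CH2Cl2/MeOH 4:1, −78 °C; then Me2S (5 equiv), −78 to 25 °C
Reagents that add atoms: ozone, [O-][O+]=O
Why: Ozonolysis; electrophilic ozone should cleave the electron-rich 1,1-disubstituted isopropenyl alkene much faster than the electron-poor enoate alkene of ring A.

Step 10
Reactants: 16 methyl ketone
Product: 17 enol triflate (C7 carries C(OTf)=CH2; ring A enoate unchanged)
Conditions: KN(SiMe3)2 (1.05 equiv), THF, −78 °C; then PhNTf2 (1.1 equiv)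
Reagents that add atoms: N-phenylbis(trifluoromethanesulfonimide) (PhNTf2), O=S(=O)(N(c1ccccc1)S(=O)(=O)C(F)(F)F)C(F)(F)F
Why: Kinetic enol triflate formation; deprotonation of the methyl ketone at its methyl group should be far faster than γ-deprotonation of the enoate, and C7 is not enolized.

Step 11
Reactants: 17 enol triflate
Product: 18 allylic alcohol (C15 = CH2OH on the C3=C4 alkene; C7 still carries C(OTf)=CH2)
Conditions: iBu2AlH (2.5 equiv), CH2Cl2, −78 °C; aq. KNaC4H4O6 (potassium sodium tartrate) work-up
Reagents that add atoms: none
Why: 1,2-Reduction of the conjugated ester by the aluminium hydride should give the allylic alcohol while the vinyl triflate survives at low temperature, so C15 reaches its final oxidation level before the second ester exists.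

Step 12
Reactants: 18 allylic alcohol
Product: 19 methyl 15-hydroxy-5α-H-eudesma-3,11(13)-dien-12-oate
Conditions: Pd(OAc)2 (5 mol %), 1,3-bis(diphenylphosphino)propane (5 mol %), CO (1 atm), MeOH (20 equiv), Et3N (2 equiv), DMF, 50 °C
Reagents that add atoms: carbon monoxide, [C-]#[O+]; methanol, CO
Why: Palladium-catalysed alkoxycarbonylation of the vinyl triflate should install the C7 acrylate methyl ester and tolerate the free primary alcohol.

Step 13
Reactants: 20 (E)-p-coumaric acid
Product: 21 (Z)-p-coumaric acid
Conditions: hν (365 nm), MeOH, 25 °C, N2; chromatography with exclusion of light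
Reagents that add atoms: none
Why: Alkene photoisomerization of the cinnamic chromophore should give a photostationary mixture from which the Z acid is separated.

Step 14
Reactants: 19 hydroxy acrylate; 21 (Z)-p-coumaric acid
Product: 22 target, methyl 15-[(Z)-4-hydroxycinnamoyloxy]-5α-H-eudesma-3,11(13)-dien-12-oate
Conditions: PPh3 (1.3 equiv), diisopropyl azodicarboxylate (1.3 equiv), THF, 0 °C, dark
Reagents that add atoms: none
Why: Mitsunobu esterification; the carboxylic acid, far more acidic than the phenol, should displace the oxyphosphonium of the primary allylic alcohol by SN2, so no phenol protection and no acylating conditions that endanger the Z alkene are needed.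

**Compound list**
1 | (+)-dihydrocarvone, (2R,5R)-2-methyl-5-(prop-1-en-2-yl)cyclohexan-1-one | CC(=C)[C@@H]1CC[C@@H](C)C(=O)C1 | starting material
2 | (R)-1-phenylethylamine | C[C@@H](N)c1ccccc1 | starting material
3 | tert-butyl acrylate | C=CC(=O)OC(C)(C)C | starting material
4 | N-[(R)-1-phenylethyl]imine of 1 (reacts as its C5=C10 enamine tautomer) | CC(=C)[C@@H]1CC[C@@H](C)C(=N[C@H](C)c2ccccc2)C1 | intermediate
5 | C10-alkylated imine (imine of 6 with 2) | CC(=C)[C@@H]1CC[C@@](C)(CCC(=O)OC(C)(C)C)C(=N[C@H](C)c2ccccc2)C1 | intermediate
6 | tert-butyl 3-[(1S,4R)-1-methyl-2-oxo-4-(prop-1-en-2-yl)cyclohexyl]propanoate | CC(=C)[C@@H]1CC[C@@](C)(CCC(=O)OC(C)(C)C)C(=O)C1 | intermediate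
7 | C5–C6 enol triflate of 6 | CC(=C)[C@@H]1CC[C@@](C)(CCC(=O)OC(C)(C)C)C(OS(=O)(=O)C(F)(F)F)=C1 | intermediate
8 | ethoxy diene (1-ethoxyvinyl group on C5 of the C5=C6 cyclohexene) | CC(=C)[C@@H]1CC[C@@](C)(CCC(=O)OC(C)(C)C)C(C(=C)OCC)=C1 | intermediate
9 | methyl enone (acetyl on C5 of the C5=C6 cyclohexene) | CC(=C)[C@@H]1CC[C@@](C)(CCC(=O)OC(C)(C)C)C(C(C)=O)=C1 | intermediate
10 | C5-epimeric methyl ketone (5β-H, acetyl axial) | CC(=C)[C@@H]1CC[C@@](C)(CCC(=O)OC(C)(C)C)[C@@H](C(C)=O)C1 | intermediate
11 | methyl ketone (5α-H, acetyl equatorial, trans to the C10 arm) | CC(=C)[C@@H]1CC[C@@](C)(CCC(=O)OC(C)(C)C)[C@H](C(C)=O)C1 | intermediate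
12 | terminal enol triflate (C(OTf)=CH2 on C5) | CC(=C)[C@@H]1CC[C@@](C)(CCC(=O)OC(C)(C)C)[C@H](C(=C)OS(=O)(=O)C(F)(F)F)C1 | intermediate
13 | acrylate tert-butyl ester (C(=CH2)CO2Me on C5) | CC(=C)[C@@H]1CC[C@@](C)(CCC(=O)OC(C)(C)C)[C@H](C(=C)C(=O)OC)C1 | intermediate
14 | acid (CH2CH2CO2H arm on C10, C(=CH2)CO2Me on C5) | CC(=C)[C@@H]1CC[C@@](C)(CCC(=O)O)[C@H](C(=C)C(=O)OC)C1 | intermediate
15 | methyl 5α-H-eudesma-3,11-dien-15-oate (7β-isopropenyl, 10β-methyl) | CC(=C)[C@@H]1CC[C@@]2(C)CCC=C(C(=O)OC)[C@@H]2C1 | intermediate
16 | 7β-acetyl analogue of 15 (methyl ketone) | CC(=O)[C@@H]1CC[C@@]2(C)CCC=C(C(=O)OC)[C@@H]2C1 | intermediate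
17 | enol triflate of 16 (C(OTf)=CH2 on C7) | C=C(OS(=O)(=O)C(F)(F)F)[C@@H]1CC[C@@]2(C)CCC=C(C(=O)OC)[C@@H]2C1 | intermediate
18 | allylic alcohol (C15 CH2OH; vinyl triflate on C7) | C=C(OS(=O)(=O)C(F)(F)F)[C@@H]1CC[C@@]2(C)CCC=C(CO)[C@@H]2C1 | intermediate
19 | methyl 15-hydroxy-5α-H-eudesma-3,11(13)-dien-12-oate | C=C(C(=O)OC)[C@@H]1CC[C@@]2(C)CCC=C(CO)[C@@H]2C1 | intermediate
20 | (E)-p-coumaric acid | OC(=O)/C=C/c1ccc(O)cc1 | starting material
21 | (Z)-p-coumaric acid | OC(=O)/C=C\c1ccc(O)cc1 | intermediate
22 | methyl 15-[(Z)-4-hydroxycinnamoyloxy]-5α-H-eudesma-3,11(13)-dien-12-oate (CNP0161949.2) | C=C(C(=O)OC)[C@@H]1CC[C@@]2(C)CCC=C(COC(=O)/C=C\c3ccc(O)cc3)[C@@H]2C1 | target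

**Step count**
Total step count: 14. Longest linear sequence: 13 steps (steps 1–12 and 14; step 13 prepares the acid partner).

**Steps most likely to fail**

1. Step 8. The C2 radical may lose a hydrogen atom to cobalt before it cyclizes, hydrogen may be removed from C5 instead of C3 after cyclization, or the photocatalyst may attack the isopropenyl group.

2. Step 1. Facial control at C10 may be insufficient because the auxiliary must override the intrinsic preference of the enamine for attack cis to the isopropenyl group, and addition to the tert-butyl acrylate may be slow. The fallback sets out from 1 and comes back at 6. The more substituted potassium enolate of 1 (equilibrating conditions) is trapped with allyl chloroformate as the allyl enol carbonate F1. Palladium-catalysed decarboxylative asymmetric allylic alkylation (Pd2(dba)3, (S)-tert-butyl-PHOX; the ligand enantiomer is switched if the sense is wrong) should set C10 under catalyst control in the 2-allyl ketone F2. Chemoselective hydroboration of the monosubstituted alkene with disiamylborane and oxidative work-up gives the primary alcohol F3, and oxidation (TEMPO, PhI(OAc)2, then NaClO2) gives the keto acid F4. Esterification with Boc2O, DMAP and t-BuOH then gives 6.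

3. Step 14. The coumarate may isomerize from Z to E in the presence of the phosphine, and alkylation may compete at the phenol or at the allylic terminus. The fallback sets out from 19 and comes back at 22. Alcohol 19 is converted with CBr4 and PPh3 into the allylic bromide F5 before the Z acid is present. The caesium carboxylate of 21 (Cs2CO3, 0.5 equiv, DMF, 0 °C, dark) should then displace bromide by SN2 at the primary carbon to give 22.

**Further compounds**
F1 | step 1 | allyl enol carbonate of 1 (C5=C10 enol) | CC(=C)[C@@H]1CCC(C)=C(OC(=O)OCC=C)C1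
F2 | step 1 | 2-allyl-2-methyl ketone (allyl α on C10, methyl β) | CC(=C)[C@@H]1CC[C@@](C)(CC=C)C(=O)C1
F3 | step 1 | primary alcohol (3-hydroxypropyl arm on C10) | CC(=C)[C@@H]1CC[C@@](C)(CCCO)C(=O)C1
F4 | step 1 | keto acid (propanoic acid arm on C10) | CC(=C)[C@@H]1CC[C@@](C)(CCC(=O)O)C(=O)C1
F5 | step 14 | allylic bromide (C15 CH2Br) of 19 | C=C(C(=O)OC)[C@@H]1CC[C@@]2(C)CCC=C(CBr)[C@@H]2C1
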